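**Strategy**

Ring A (C1–C5, C10) carries no functional group and is flanked by two quaternary carbons, the gem-dimethyl C4 and the angular C10. It is therefore disconnected at C1–C2 and C3–C4, so that a two-carbon unit (C2–C3) is stitched between a tertiary C4 radical and a C1 aldehyde on a finished ring B. In one pot, iron-hydride hydrogen-atom transfer to a C5 isopropenyl group gives the C4 radical, which adds to vinyltriphenylphosphonium bromide (C3–C4); the phosphonium salt then closes ring A by intramolecular Wittig reaction with the C10 formyl group (C1–C2). The precursor, a cyclohexanone carrying all ring B substituents, comes from (+)-verbenone, whose cyclobutane steers C10 and C9 and is then cleaved to the isopropenyl group.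

Key step: step 8

Remark: atoms carry labdane numbers (ring A: C1–C5 and C10; ring B: C5–C10; C17 is the carboxyl carbon; C11–C16 the side chain); compounds 1, 5 and 15 are assumed to be purchasable as shown (5 is otherwise one allylic oxidation from (+)-α-pinene).

**Route**

Step 1
Reactants: 1 methyl hydrogen (R)-3-methylglutarate
Product: 2 methyl (3R)-5-hydroxy-3-methylpentanoate
Conditions: BH3·SMe2, THF, −10 °C → rt; MeOH quench
Reagents that add atoms: none
Why: Borane reduces a free carboxylic acid through its acyloxyborane far faster than a methyl ester (chemoselective borane reduction), so only the acid terminus becomes the primary alcohol and the stereocentre is untouched.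

Step 2
Reactants: 2 methyl (3R)-5-hydroxy-3-methylpentanoate
Product: 3 methyl (3R)-3-methyl-5-(pivaloyloxy)pentanoate
Conditions: tBuCOCl, Et3N, DMAP (cat.), CH2Cl2, 0 °C → rt
Reagents that add atoms: pivaloyl chloride, CC(C)(C)C(Cl)=O
Why: DMAP-catalysed acylation (esterification) of the primary alcohol gives a pivalate, chosen because it has no α-hydrogen and should withstand the later enolate, Lewis-acid, hydrogen-atom-transfer and amide-base steps.

Step 3
Reactants: 3 methyl (3R)-3-methyl-5-(pivaloyloxy)pentanoate
Product: 4 (3R)-3-methyl-5-oxopentyl pivalate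
Conditions: iBu2AlH (1.05 equiv), CH2Cl2, −78 °C; aqueous potassium sodium tartrate
Reagents that add atoms: none
Why: Partial reduction with diisobutylaluminium hydride at low temperature stops at the aluminium hemiacetal of the unhindered methyl ester, which collapses to the aldehyde on work-up, while the bulky pivalate reacts much more slowly.

Step 4
Reactants: 5 (1R,5R)-(+)-verbenone; 4 (3R)-3-methyl-5-oxopentyl pivalate
Product: 7 3-[(3R)-1-hydroxy-3-methyl-5-(pivaloyloxy)pentyl]-4,6,6-trimethyl-4-vinylbicyclo[3.1.1]heptan-2-one (vinyl anti to the gem-dimethyl bridge; C9 and carbinol centres as a mixture), via bromomagnesium enolate 6 (not isolated)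
Conditions: CH2=CHMgBr (1.2 equiv), CuBr·SMe2 (10 mol %), THF, −40 → −20 °C; then 4 (1.3 equiv), −78 °C; aqueous NH4Cl
Reagents that add atoms: vinylmagnesium bromide, C=C[Mg]Br
Why: Copper-catalysed 1,4-addition of the vinyl Grignard reagent should take place on the face opposite the gem-dimethyl bridge and so set the quaternary carbon (future C10) with the vinyl group (future C1) trans to the bridge carbon (future C4), and the enolate, which can form only toward C9 because the other α-carbon is a bridgehead, adds to aldehyde 4 (tandem conjugate addition–aldol reaction), the two uncontrolled new centres being erased in steps 5 and 6.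

Step 5
Reactants: 7 aldol adduct
Product: 9 4,6,6-trimethyl-3-[(3S)-3-methyl-5-(pivaloyloxy)pentylidene]-4-vinylbicyclo[3.1.1]heptan-2-one (alkene geometry not defined), via mesylate 8 (not isolated)
Conditions: MeSO2Cl, Et3N, CH2Cl2, 0 °C; then DBU, rt
Reagents that add atoms: none
Why: Mesylation of the secondary alcohol and E1cB elimination through the ketone enolate (dehydration completing an aldol condensation) should give the conjugated exocyclic enone, whose geometry is of no consequence.

Step 6
Reactants: 9 alkylidene vinyl ketone
Product: 11 4-formyl-4,6,6-trimethyl-3-[(3S)-3-methyl-5-(pivaloyloxy)pentyl]bicyclo[3.1.1]heptan-2-one (formyl anti and side chain syn to the gem-dimethyl bridge), via alkylidene keto aldehyde 10 (not isolated)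
Conditions: O3, EtOAc, −78 °C (Sudan Red 7B end point); N2 purge; then H2 (1 atm), 10% Pd/C, −78 °C → rt
Reagents that add atoms: ozone, [O-][O+]=O
Why: Ozone should cleave the electron-neutral vinyl group much faster than the electron-poor enone alkene (ozonolysis with hydrogenolytic work-up), and the same palladium catalyst then saturates the alkylidene from the face opposite the gem-dimethyl bridge (heterogeneous hydrogenation, as for verbenone itself), so that hydrogen enters C9 anti to the bridge and the side chain becomes cis to the ring methyl group, the kinetic configuration required at C9.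

Step 7
Reactants: 11 bicyclic keto aldehyde
Product: 14 (2R,3S,4S)-3-formyl-3-methyl-2-[(3S)-3-methyl-5-(pivaloyloxy)pentyl]-4-(prop-1-en-2-yl)cyclohexan-1-one (side chain at C9 and methyl at C10 and isopropenyl at C5 all cis; formyl trans to both neighbours), via tertiary iodide silyl enol ether 12 (not isolated), via isopropenyl silyl enol ether 13 (not isolated)
Conditions: Me3SiI (2.5 equiv), CH2Cl2, −40 → 0 °C; then DBU, 0 °C → rt; then 1 M HCl (aq), THF, 0 °C
Reagents that add atoms: none
Why: Iodotrimethylsilane silylates the ketone, the strained bridgehead–CMe2 bond ionises to the tertiary cation that iodide captures (Lewis acid/halide ring opening of a cyclobutyl ketone of the nopinone type), DBU removes HI toward a methyl group (E2) while the ketone is still held as the C7–C8 silyl enol ether so that C9 cannot enolise, and mild acid returns the ketone, the aldehyde having been masked only reversibly as its α-iodo silyl ether.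

Step 8
Reactants: 14 monocyclic keto aldehyde; 15 vinyltriphenylphosphonium bromide
Product: 17 (5S,9R,10S,13S)-15-(pivaloyloxy)-17-norlabd-1-en-8-one, via alkylphosphonium bromide 16 (not isolated)
Conditions: Fe(acac)3 (0.3 equiv), PhSiH3 (2.5 equiv), 15 (1.5 equiv), EtOH, 60 °C; then solvent exchange to THF, K2CO3, 18-crown-6, 65 °C
Reagents that add atoms: none
Why: Proposed new method: an iron hydride formed from Fe(acac)3 and phenylsilane transfers a hydrogen atom to the CH2 terminus of the isopropenyl group (Markovnikov hydrogen-atom transfer) to give the tertiary C4 radical, which adds to the strongly electrophilic alkene of 15 and forms the C3–C4 bond, and the α-phosphonio radical is reduced by divalent iron and protonated (radical–polar crossover) or quenched by a second hydrogen atom to give salt 16, from which carbonate generates the ylide that closes ring A on the C10 formyl group (C1–C2, formed as C1=C2). The closest known reactions are the iron-catalysed reductive coupling of alkenes with electron-poor alkenes, the iron-catalysed radical–polar crossover annulation in which the same kind of radical adds to an enal and the ring is closed by aldol addition, the photoredox conjunctive olefination through vinylphosphonium salts, and the Schweizer annulation. Ring A closes by 6-exo attack of the ylide carbon on the aldehyde (intramolecular Wittig reaction), and because C4 and the formyl carbon are trans-diequatorial on ring B the ring fusion can only be trans. No new stereocentre arises, since C4 carries two methyl groups and C1 and C2 become an alkene. The step needs chemoselectivity for the 1,1-disubstituted alkene over ketone, aldehyde and ester, which hydrogen-atom transfer provides, and the excess of 15 should outrun reduction of the radical. A base just strong enough for the phosphonium salt is chosen so that the ketone is not enolised toward C9.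

Step 9
Reactants: 17 octalone
Product: 18 (5S,9R,10S,13S)-15-(pivaloyloxy)-17-norlabdan-8-one
Conditions: H2 (1 atm), 10% Pd/C, EtOAc, rt
Reagents that add atoms: none
Why: Catalytic hydrogenation should saturate the unhindered cis-disubstituted C1=C2 alkene without touching ketone or pivalate, and no stereocentre is formed.

Step 10
Reactants: 18 decalone
Product: 19 (5S,9R,10S,13S)-15-(pivaloyloxy)-17-norlabd-7-en-8-yl trifluoromethanesulfonate
Conditions: KN(SiMe3)2, THF, −78 °C; then PhNTf2, −78 → 0 °C; aqueous NH4Cl
Reagents that add atoms: N-phenylbis(trifluoromethanesulfonimide), O=S(=O)(N(c1ccccc1)S(=O)(=O)C(F)(F)F)C(F)(F)F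
Why: The amide base should remove a proton from the unhindered C7 methylene and not from the tertiary C9–H next to the quaternary C10 (kinetic enolate formation), and O-sulfonylation fixes the C7=C8 enol triflate without touching C9.

Step 11
Reactants: 19 enol triflate
Product: 20 methyl (5S,9R,10S,13S)-15-(pivaloyloxy)labd-7-en-17-oate
Conditions: Pd(OAc)2 (5 mol %), dppf (10 mol %), CO (1 atm), MeOH, Et3N, DMF, 60 °C
Reagents that add atoms: carbon monoxide, [C-]#[O+]; methanol, CO
Why: Oxidative addition of zerovalent palladium to the enol triflate, CO insertion and methanolysis of the acylpalladium (palladium-catalysed alkoxycarbonylation) install C17 on C8 with the C7=C8 double bond already in place.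

Step 12
Reactants: 20 methyl ester
Product: 21 (5S,9R,10S,13S)-15-hydroxylabd-7-en-17-oic acid
Conditions: KOH, MeOH/H2O, reflux; then 1 M HCl
Reagents that add atoms: water, O
Why: Saponification should cleave the methyl ester and the pivalate in one operation, and C9 is not acidic in the enoate and is unaffected.

Step 13
Reactants: 21 hydroxy acid
Product: 22 (5S,9R,10S,13S)-15-acetoxylabd-7-en-17-oic acid
Conditions: Ac2O, pyridine, DMAP (cat.), CH2Cl2, 0 °C → rt; aqueous NaHCO3 then dilute HCl
Reagents that add atoms: acetic anhydride, CC(=O)OC(C)=O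
Why: DMAP-catalysed acetylation esterifies the primary alcohol, and any mixed anhydride formed at the carboxylic acid is hydrolysed in the aqueous work-up.

**Compound list**

1 | methyl hydrogen (R)-3-methylglutarate | COC(=O)C[C@H](C)CC(=O)O | starting material
2 | methyl (3R)-5-hydroxy-3-methylpentanoate | COC(=O)C[C@H](C)CCO | intermediate
3 | methyl (3R)-3-methyl-5-(pivaloyloxy)pentanoate | COC(=O)C[C@H](C)CCOC(=O)C(C)(C)C | intermediate
4 | (3R)-3-methyl-5-oxopentyl pivalate | O=CC[C@H](C)CCOC(=O)C(C)(C)C | intermediate
5 | (1R,5R)-(+)-verbenone | CC1=CC(=O)[C@@H]2C[C@H]1C2(C)C | starting material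
6 | bromomagnesium enolate of 4,6,6-trimethyl-4-vinylbicyclo[3.1.1]heptan-2-one (vinyl anti to the bridge) | C=C[C@@]1(C)[C@H]2C[C@H](C2(C)C)C(O[Mg]Br)=C1 | intermediate
7 | aldol adduct, 3-[(3R)-1-hydroxy-3-methyl-5-(pivaloyloxy)pentyl]-4,6,6-trimethyl-4-vinylbicyclo[3.1.1]heptan-2-one (C9 and carbinol centres undefined) | C=C[C@@]1(C)[C@H]2C[C@H](C2(C)C)C(=O)C1C(O)C[C@H](C)CCOC(=O)C(C)(C)C | intermediate
8 | methanesulfonate of 7 | C=C[C@@]1(C)[C@H]2C[C@H](C2(C)C)C(=O)C1C(OS(C)(=O)=O)C[C@H](C)CCOC(=O)C(C)(C)C | intermediate
9 | 4,6,6-trimethyl-3-[(3S)-3-methyl-5-(pivaloyloxy)pentylidene]-4-vinylbicyclo[3.1.1]heptan-2-one (alkene geometry undefined) | C=C[C@@]1(C)[C@H]2C[C@H](C2(C)C)C(=O)C1=CC[C@H](C)CCOC(=O)C(C)(C)C | intermediate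
10 | 4-formyl analogue of 9 (alkylidene keto aldehyde) | O=C[C@@]1(C)[C@H]2C[C@H](C2(C)C)C(=O)C1=CC[C@H](C)CCOC(=O)C(C)(C)C | intermediate
11 | 4-formyl-4,6,6-trimethyl-3-[(3S)-3-methyl-5-(pivaloyloxy)pentyl]bicyclo[3.1.1]heptan-2-one (formyl anti, side chain syn to the bridge) | O=C[C@@]1(C)[C@H]2C[C@H](C2(C)C)C(=O)[C@@H]1CC[C@H](C)CCOC(=O)C(C)(C)C | intermediate
12 | ring-opened trimethylsilyl enol ether (C7=C8) with a 2-iodopropan-2-yl group at C5 | CC(C)(C)C(=O)OCC[C@@H](C)CC[C@H]1C(O[Si](C)(C)C)=CC[C@@H](C(C)(C)I)[C@]1(C)C=O | intermediate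
13 | ring-opened trimethylsilyl enol ether (C7=C8) with an isopropenyl group at C5 | CC(C)(C)C(=O)OCC[C@@H](C)CC[C@H]1C(O[Si](C)(C)C)=CC[C@@H](C(C)=C)[C@]1(C)C=O | intermediate
14 | (2R,3S,4S)-3-formyl-3-methyl-2-[(3S)-3-methyl-5-(pivaloyloxy)pentyl]-4-(prop-1-en-2-yl)cyclohexan-1-one | CC(C)(C)C(=O)OCC[C@@H](C)CC[C@H]1C(=O)CC[C@@H](C(C)=C)[C@]1(C)C=O | intermediate
15 | vinyltriphenylphosphonium bromide | C=C[P+](c1ccccc1)(c1ccccc1)c1ccccc1.[Br-] | starting material
16 | alkylphosphonium bromide (C4–C3H2–C2H2–PPh3 on C5 of 14, formyl intact) | CC(C)(C)C(=O)OCC[C@@H](C)CC[C@H]1C(=O)CC[C@@H](C(C)(C)CC[P+](c2ccccc2)(c2ccccc2)c2ccccc2)[C@]1(C)C=O.[Br-] | intermediate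
17 | (5S,9R,10S,13S)-15-(pivaloyloxy)-17-norlabd-1-en-8-one | CC(C)(C)C(=O)OCC[C@@H](C)CC[C@H]1C(=O)CC[C@H]2C(C)(C)CC=C[C@]12C | intermediate
18 | (5S,9R,10S,13S)-15-(pivaloyloxy)-17-norlabdan-8-one | CC(C)(C)C(=O)OCC[C@@H](C)CC[C@H]1C(=O)CC[C@H]2C(C)(C)CCC[C@]12C | intermediate
19 | (5S,9R,10S,13S)-15-(pivaloyloxy)-17-norlabd-7-en-8-yl trifluoromethanesulfonate | CC(C)(C)C(=O)OCC[C@@H](C)CC[C@H]1C(OS(=O)(=O)C(F)(F)F)=CC[C@H]2C(C)(C)CCC[C@]12C | intermediate
20 | methyl (5S,9R,10S,13S)-15-(pivaloyloxy)labd-7-en-17-oate | CC(C)(C)C(=O)OCC[C@@H](C)CC[C@H]1C(C(=O)OC)=CC[C@H]2C(C)(C)CCC[C@]12C | intermediate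
21 | (5S,9R,10S,13S)-15-hydroxylabd-7-en-17-oic acid | OCC[C@@H](C)CC[C@H]1C(C(=O)O)=CC[C@H]2C(C)(C)CCC[C@]12C | intermediate
22 | (5S,9R,10S,13S)-15-acetoxylabd-7-en-17-oic acid | CC(=O)OCC[C@@H](C)CC[C@H]1C(C(=O)O)=CC[C@H]2C(C)(C)CCC[C@]12C | target

**Summary**

Total step count: 13.
Longest linear sequence: 13 steps (1 → 22, steps 1–13); 10 steps from 5.

**Steps most likely to fail**

Step 8 (proposed new method). The C4 radical may be reduced to an isopropyl group before it adds to 15, the radical addition to the phosphonium salt may be slow, or ylide formation and ring closure may stay incomplete. The fallback uses known chemistry and sets out from 14: the iron-catalysed radical–polar crossover annulation with acrolein (Fe(acac)3, PhSiH3, EtOH/ethylene glycol) forms C3–C4 by Giese addition and C1–C2 by aldol addition of the iron enolate to the C10 formyl group, giving β-hydroxy aldehyde F1. Dehydration (MeSO2Cl, Et3N, then DBU) gives enal F2. Tsuji–Wilkinson decarbonylation with RhCl(PPh3)3 (stoichiometric, PhCN, heat) removes the C2 formyl group with the C1=C2 alkene retained and comes back to the route at 17.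

Step 7. The formyl oxygen may capture the C4 cation (cyclic acetal formation), elimination may run toward C5 (isopropylidene), or acid may enolise the ketone toward C9. The fallback opens the cyclobutane before the aldehyde exists and sets out from 9: copper hydride-catalysed 1,4-reduction ([(Ph3P)CuH]6, PhSiH3, then kinetic protonation anti to the bridge) gives vinyl ketone F3. HBr in AcOH at 0 °C opens the cyclobutane to tertiary bromide F4 with the vinyl group intact. Ozonolysis of the only alkene (O3, then Me2S) gives bromo keto aldehyde F5, and dehydrobromination (DBU, toluene, heat) comes back to the route at 14.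

Step 6. Ozone may attack the enone alkene, the hydrogenation may be incompletely face-selective, or C9 may be eroded later by enolisation; the two C9 epimers of these 2-alkyl ketones are expected to be close in energy, so the centre has to be held under kinetic control. The fallback corrects C9 at the decalone stage and sets out from 18 (as a C9 mixture): thermodynamic enol silylation (Me3SiCl, Et3N, DMF, heat) should give the tetrasubstituted C8=C9 silyl enol ether F6. Fluoride-triggered kinetic protonation (Bu4NF, AcOH, THF, −78 °C) delivers the proton axially from the α face, anti to the axial C10 methyl group, and comes back to the route at 18 with the 9α-H configuration.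

**Further compounds**

F1 | step 8 | (5S,9R,10S,13S)-2-formyl-1-hydroxy-15-(pivaloyloxy)-17-norlabdan-8-one (C1 and C2 undefined) | CC(C)(C)C(=O)OCC[C@@H](C)CC[C@H]1C(=O)CC[C@H]2C(C)(C)CC(C=O)C(O)[C@]12C
F2 | step 8 | (5S,9R,10S,13S)-2-formyl-15-(pivaloyloxy)-17-norlabd-1-en-8-one | CC(C)(C)C(=O)OCC[C@@H](C)CC[C@H]1C(=O)CC[C@H]2C(C)(C)CC(C=O)=C[C@]12C
F3 | step 7 | 4,6,6-trimethyl-3-[(3S)-3-methyl-5-(pivaloyloxy)pentyl]-4-vinylbicyclo[3.1.1]heptan-2-one (vinyl anti, side chain syn to the bridge) | C=C[C@@]1(C)[C@H]2C[C@H](C2(C)C)C(=O)[C@@H]1CC[C@H](C)CCOC(=O)C(C)(C)C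
F4 | step 7 | 4-(2-bromopropan-2-yl)-3-methyl-2-[(3S)-3-methyl-5-(pivaloyloxy)pentyl]-3-vinylcyclohexan-1-one (ring configuration as in 14) | CC(C)(C)C(=O)OCC[C@@H](C)CC[C@H]1C(=O)CC[C@@H](C(C)(C)Br)[C@]1(C)C=C
F5 | step 7 | 4-(2-bromopropan-2-yl)-3-formyl-3-methyl-2-[(3S)-3-methyl-5-(pivaloyloxy)pentyl]cyclohexan-1-one (ring configuration as in 14) | CC(C)(C)C(=O)OCC[C@@H](C)CC[C@H]1C(=O)CC[C@@H](C(C)(C)Br)[C@]1(C)C=O
F6 | step 6 | (5S,10S,13S)-15-(pivaloyloxy)-8-(trimethylsilyloxy)-17-norlabd-8-ene | CC(C)(C)C(=O)OCC[C@@H](C)CCC1=C(O[Si](C)(C)C)CC[C@H]2C(C)(C)CCC[C@]12C
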